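**Strategy.** The route rests on cutting the sp2–sp2 single bond between C3 of the furan-2(5H)-one ring (the carbon alpha to the lactone carbonyl) and the outer carbon of the E-vinyl group on the fully substituted oxirane carbon of the 7-oxabicyclo[4.1.0]heptane ring. A Suzuki–Miyaura coupling forms this bond in the last step and joins the complete, unprotected C26 bromobutenolide polyenyne to the unprotected C11 epoxycyclohexyl alkenylboronate, delivering the target directly with all four stereocentres and six alkene geometries already set. It exploits the alpha-bromo enoate character of C3 and the fixed E-alkenyl boron terminus. Both rings come from one actinol-derived enol triflate.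

Key step: step 19

Assumption: (4R,6R)-actinol 1, (2E)-3-methylpent-2-en-4-yn-1-ol 4 and propiolic acid 14 are taken as commercial; all polyene intermediates are handled under argon with exclusion of light.

Step 1
Reactants: 1 (4R,6R)-4-hydroxy-2,2,6-trimethylcyclohexan-1-one
Product: 2 (4R,6R)-4-{[tert-butyl(dimethyl)silyl]oxy}-2,2,6-trimethylcyclohexan-1-one
Conditions: TBSCl, imidazole, DMF, 23 °C
Reagents that add atoms: tert-butyl(chloro)dimethylsilane CC(C)(C)[Si](C)(C)Cl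
Why: Imidazole-promoted silylation protects the only hydroxyl group and leaves both stereocentres untouched.

Step 2
Reactants: 2 (4R,6R)-4-{[tert-butyl(dimethyl)silyl]oxy}-2,2,6-trimethylcyclohexan-1-one
Product: 3 (4R)-4-{[tert-butyl(dimethyl)silyl]oxy}-2,6,6-trimethylcyclohex-1-en-1-yl trifluoromethanesulfonate
Conditions: LiN(iPr)2, THF, −78 → 0 °C; then PhNTf2, 0 → 23 °C
Reagents that add atoms: N-phenylbis(trifluoromethanesulfonimide) O=S(=O)(N(c1ccccc1)S(=O)(=O)C(F)(F)F)C(F)(F)F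
Why: The ketone has a single alpha-hydrogen, so enolisation can give only the tetrasubstituted enolate, which is trapped on oxygen (enol triflate formation); the C6 centre becomes sp2 and the silyloxy-bearing centre is unchanged.

Step 3
Reactants: 3 (4R)-4-{[tert-butyl(dimethyl)silyl]oxy}-2,6,6-trimethylcyclohex-1-en-1-yl trifluoromethanesulfonate; 4 (2E)-3-methylpent-2-en-4-yn-1-ol
Product: 5 (2E)-5-[(4R)-4-{[tert-butyl(dimethyl)silyl]oxy}-2,6,6-trimethylcyclohex-1-en-1-yl]-3-methylpent-2-en-4-yn-1-ol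
Conditions: Pd(PPh3)4 (5 mol %), CuI (10 mol %), Et3N, DMF, 23 → 50 °C
Reagents that add atoms: none
Why: Sonogashira coupling of a vinyl triflate with a terminal alkyne tolerates the free allylic alcohol and carries the E-enyne through unchanged.

Step 4
Reactants: 5 (2E)-5-[(4R)-4-{[tert-butyl(dimethyl)silyl]oxy}-2,6,6-trimethylcyclohex-1-en-1-yl]-3-methylpent-2-en-4-yn-1-ol
Product: 6 (2E)-5-[(4R)-4-{[tert-butyl(dimethyl)silyl]oxy}-2,6,6-trimethylcyclohex-1-en-1-yl]-3-methylpent-2-en-4-ynal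
Conditions: activated MnO2, CH2Cl2, 23 °C
Reagents that add atoms: none
Why: MnO2 oxidises only the allylic alcohol to the enal (allylic oxidation) and does not touch the silyl ether or the enyne.

Step 5
Reactants: 6 (2E)-5-[(4R)-4-{[tert-butyl(dimethyl)silyl]oxy}-2,6,6-trimethylcyclohex-1-en-1-yl]-3-methylpent-2-en-4-ynal
Product: 7 (2E,4E)-7-[(4R)-4-{[tert-butyl(dimethyl)silyl]oxy}-2,6,6-trimethylcyclohex-1-en-1-yl]-5-methylhepta-2,4-dien-6-ynal
Conditions: Ph3P=CHCHO, toluene, 80 °C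
Reagents that add atoms: (triphenylphosphoranylidene)acetaldehyde O=CC=P(c1ccccc1)(c1ccccc1)c1ccccc1
Why: Wittig olefination with the stabilised formyl ylide adds two carbons E-selectively, and the less electrophilic dienal product should resist a second homologation.

Step 6
Reactants: 4 (2E)-3-methylpent-2-en-4-yn-1-ol
Product: 9 (2E)-3-methyl-5-(trimethylsilyl)pent-2-en-4-yn-1-ol, via bis-silylated enynol 8 (not isolated)
Conditions: n-BuLi (2.2 equiv), THF, −78 °C; TMSCl (2.2 equiv), −78 → 23 °C; then dilute HCl (aq), 23 °C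
Reagents that add atoms: chlorotrimethylsilane C[Si](C)(C)Cl
Why: Double deprotonation and bis-silylation followed by selective hydrolysis of the labile O–Si bond leaves the C-silylated alkyne (alkyne protection), which blocks acetylide formation in step 9.

Step 7
Reactants: 9 (2E)-3-methyl-5-(trimethylsilyl)pent-2-en-4-yn-1-ol
Product: 10 [(3E)-5-bromo-3-methylpent-3-en-1-yn-1-yl](trimethyl)silane
Conditions: CBr4, PPh3, CH2Cl2, 0 °C
Reagents that add atoms: tetrabromomethane BrC(Br)(Br)Br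
Why: Appel bromination converts the primary allylic alcohol into the bromide by direct SN2 displacement under neutral conditions, so the E-alkene is kept.

Step 8
Reactants: 10 [(3E)-5-bromo-3-methylpent-3-en-1-yn-1-yl](trimethyl)silane
Product: 11 diethyl [(2E)-3-methyl-5-(trimethylsilyl)pent-2-en-4-yn-1-yl]phosphonate
Conditions: P(OEt)3, neat, 100 °C
Reagents that add atoms: triethyl phosphite CCOP(OCC)OCC
Why: Michaelis–Arbuzov reaction of the reactive allylic bromide gives the allylic phosphonate without changing the alkene geometry.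

Step 9
Reactants: 7 (2E,4E)-7-[(4R)-4-{[tert-butyl(dimethyl)silyl]oxy}-2,6,6-trimethylcyclohex-1-en-1-yl]-5-methylhepta-2,4-dien-6-ynal; 11 diethyl [(2E)-3-methyl-5-(trimethylsilyl)pent-2-en-4-yn-1-yl]phosphonate
Product: 12 tert-butyl{[(1R)-4-[(3E,5E,7E,9E)-3,10-dimethyl-12-(trimethylsilyl)dodeca-3,5,7,9-tetraene-1,11-diyn-1-yl]-3,5,5-trimethylcyclohex-3-en-1-yl]oxy}dimethylsilane
Conditions: NaN(SiMe3)2, THF, −78 → 0 °C
Reagents that add atoms: none
Why: Horner–Wadsworth–Emmons olefination of the allylic phosphonate anion with the dienal should form the central disubstituted alkene with the E geometry usual for stabilised phosphonate carbanions.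

Step 10
Reactants: 12 tert-butyl{[(1R)-4-[(3E,5E,7E,9E)-3,10-dimethyl-12-(trimethylsilyl)dodeca-3,5,7,9-tetraene-1,11-diyn-1-yl]-3,5,5-trimethylcyclohex-3-en-1-yl]oxy}dimethylsilane
Product: 13 (1R)-4-[(3E,5E,7E,9E)-3,10-dimethyldodeca-3,5,7,9-tetraene-1,11-diyn-1-yl]-3,5,5-trimethylcyclohex-3-en-1-ol
Conditions: Bu4NF (2.5 equiv), THF, 0 → 23 °C
Reagents that add atoms: none
Why: Fluoride cleaves the alkynyl C–Si bond and the silyl ether O–Si bond in one operation (desilylation) without affecting the polyene.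

Step 11
Reactants: 14 prop-2-ynoic acid
Product: 15 (2E)-2,3-dibromoprop-2-enoic acid
Conditions: Br2, CHCl3, 0 → 23 °C, dark
Reagents that add atoms: bromine BrBr
Why: Electrophilic bromination of the alkyne through a bromonium ion proceeds by anti addition, which places the C3 bromine cis to the carboxyl group.

Step 12
Reactants: 13 (1R)-4-[(3E,5E,7E,9E)-3,10-dimethyldodeca-3,5,7,9-tetraene-1,11-diyn-1-yl]-3,5,5-trimethylcyclohex-3-en-1-ol; 15 (2E)-2,3-dibromoprop-2-enoic acid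
Product: 17 (5Z)-3-bromo-5-[(2E,4E,6E,8E)-11-[(4R)-4-hydroxy-2,6,6-trimethylcyclohex-1-en-1-yl]-2,9-dimethylundeca-2,4,6,8-tetraen-10-yn-1-ylidene]furan-2(5H)-one, via bromoenynoic acid 16 (not isolated)
Conditions: Pd(PPh3)4 (5 mol %), CuI (10 mol %), Et3N, MeCN, 23 °C, dark; 15 in excess (2 equiv)
Reagents that add atoms: none
Why: Tandem Sonogashira coupling and 5-exo-dig lactonisation, in which the more electrophilic beta C–Br bond couples with retention and the cis carboxylate then adds anti across the metal-activated alkyne to fix the Z-ylidene geometry, while the excess of 15 disfavours a second coupling at the alpha-bromide of the product.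

Step 13
Reactants: 3 (4R)-4-{[tert-butyl(dimethyl)silyl]oxy}-2,6,6-trimethylcyclohex-1-en-1-yl trifluoromethanesulfonate
Product: 18 methyl (4R)-4-{[tert-butyl(dimethyl)silyl]oxy}-2,6,6-trimethylcyclohex-1-ene-1-carboxylate
Conditions: CO (1 atm), Pd(OAc)2 (cat.), PPh3, Et3N, MeOH/DMF, 60 °C
Reagents that add atoms: carbon monoxide [C-]#[O+]; methanol CO
Why: Palladium-catalysed methoxycarbonylation of the vinyl triflate (oxidative addition, CO insertion, methanolysis) installs the one-carbon unit on the ring.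

Step 14
Reactants: 18 methyl (4R)-4-{[tert-butyl(dimethyl)silyl]oxy}-2,6,6-trimethylcyclohex-1-ene-1-carboxylate
Product: 19 [(4R)-4-{[tert-butyl(dimethyl)silyl]oxy}-2,6,6-trimethylcyclohex-1-en-1-yl]methanol
Conditions: iBu2AlH (2.5 equiv), CH2Cl2, −78 → 0 °C; KNaC4H4O6 (aq)
Reagents that add atoms: none
Why: Hydride reduction of the conjugated ester with iBu2AlH gives the allylic alcohol by clean 1,2-reduction.

Step 15
Reactants: 19 [(4R)-4-{[tert-butyl(dimethyl)silyl]oxy}-2,6,6-trimethylcyclohex-1-en-1-yl]methanol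
Product: 20 [(1R,3S,6R)-3-{[tert-butyl(dimethyl)silyl]oxy}-1,5,5-trimethyl-7-oxabicyclo[4.1.0]heptan-6-yl]methanol
Conditions: Ti(OiPr)4 (cat.), D-(−)-diethyl tartrate, t-BuOOH, 4 Å molecular sieves, CH2Cl2, −20 °C
Reagents that add atoms: tert-butyl hydroperoxide CC(C)(C)OO
Why: Sharpless asymmetric epoxidation with the D-(−)-tartrate titanium complex should deliver oxygen to the alkene face anti to the silyloxy group, a matched case in which reagent control and the steric bias of the ring agree, and this sets both oxirane stereocentres.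

Step 16
Reactants: 20 [(1R,3S,6R)-3-{[tert-butyl(dimethyl)silyl]oxy}-1,5,5-trimethyl-7-oxabicyclo[4.1.0]heptan-6-yl]methanol
Product: 21 (1R,3S,6S)-3-{[tert-butyl(dimethyl)silyl]oxy}-1,5,5-trimethyl-7-oxabicyclo[4.1.0]heptane-6-carbaldehyde
Conditions: NPr4RuO4 (5 mol %), N-methylmorpholine N-oxide, 4 Å molecular sieves, CH2Cl2, 23 °C
Reagents that add atoms: none
Why: Ley–Griffith oxidation gives the aldehyde under neutral conditions that spare the epoxide, and the quaternary alpha-carbon cannot epimerise.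

Step 17
Reactants: 21 (1R,3S,6S)-3-{[tert-butyl(dimethyl)silyl]oxy}-1,5,5-trimethyl-7-oxabicyclo[4.1.0]heptane-6-carbaldehyde
Product: 22 tert-butyl(dimethyl){[(1R,3S,6S)-1,5,5-trimethyl-6-[(E)-2-(4,4,5,5-tetramethyl-1,3,2-dioxaborolan-2-yl)ethenyl]-7-oxabicyclo[4.1.0]heptan-3-yl]oxy}silane
Conditions: CrCl2 (8 equiv), LiI (4 equiv), Cl2CHB(pin) (2 equiv), THF, 23 °C
Reagents that add atoms: 2-(dichloromethyl)-4,4,5,5-tetramethyl-1,3,2-dioxaborolane CC1(C)OB(C(Cl)Cl)OC1(C)C
Why: Takai–Utimoto boryl olefination, in which the geminal dichromium species adds to the aldehyde and eliminates, should give the E-alkenylboronate selectively.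

Step 18
Reactants: 22 tert-butyl(dimethyl){[(1R,3S,6S)-1,5,5-trimethyl-6-[(E)-2-(4,4,5,5-tetramethyl-1,3,2-dioxaborolan-2-yl)ethenyl]-7-oxabicyclo[4.1.0]heptan-3-yl]oxy}silane
Product: 23 (1R,3S,6S)-1,5,5-trimethyl-6-[(E)-2-(4,4,5,5-tetramethyl-1,3,2-dioxaborolan-2-yl)ethenyl]-7-oxabicyclo[4.1.0]heptan-3-ol
Conditions: Bu4NF, AcOH (1:1), THF, 0 → 23 °C
Reagents that add atoms: none
Why: Acetic acid-buffered fluoride desilylation should remove the silyl ether without opening the epoxide, with any fluoride adduct at boron reverting to the pinacol ester on work-up.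

Step 19
Reactants: 17 (5Z)-3-bromo-5-[(2E,4E,6E,8E)-11-[(4R)-4-hydroxy-2,6,6-trimethylcyclohex-1-en-1-yl]-2,9-dimethylundeca-2,4,6,8-tetraen-10-yn-1-ylidene]furan-2(5H)-one; 23 (1R,3S,6S)-1,5,5-trimethyl-6-[(E)-2-(4,4,5,5-tetramethyl-1,3,2-dioxaborolan-2-yl)ethenyl]-7-oxabicyclo[4.1.0]heptan-3-ol
Product: 24 (5Z)-3-{(E)-2-[(1R,3S,6S)-3-hydroxy-1,5,5-trimethyl-7-oxabicyclo[4.1.0]heptan-6-yl]ethenyl}-5-[(2E,4E,6E,8E)-11-[(4R)-4-hydroxy-2,6,6-trimethylcyclohex-1-en-1-yl]-2,9-dimethylundeca-2,4,6,8-tetraen-10-yn-1-ylidene]furan-2(5H)-one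
Conditions: Pd(OAc)2 (5 mol %), SPhos (10 mol %), K3PO4 (aq), THF, 23 °C, dark
Reagents that add atoms: none
Why: Zerovalent palladium inserts into the C3–Br bond of the butenolide, the phosphate-activated E-alkenylboronate transmetalates, and reductive elimination forms the sp2–sp2 bond with retention of both alkene geometries. The closest known reaction type is the Suzuki–Miyaura coupling of alpha-bromobutenolides with alkenylboronic esters. No ring is closed and no stereocentre is created, so the four stereocentres, the oxirane and the Z-ylidene lactone are carried through as spectators. The step needs chemoselectivity for the single C–Br bond over ionisation of the vinyl oxirane and over hydrolysis of the enol lactone. The alpha-bromo enoate makes oxidative addition fast at room temperature, the fully substituted oxirane carbon disfavours allyl-palladium formation, and the mild phosphate base, short reaction time and exclusion of light should protect the lactone and the polyene.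

**Compound list**

1 | (4R,6R)-4-hydroxy-2,2,6-trimethylcyclohexan-1-one | C[C@H]1C(=O)C(C)(C)C[C@H](O)C1 | starting material
2 | (4R,6R)-4-{[tert-butyl(dimethyl)silyl]oxy}-2,2,6-trimethylcyclohexan-1-one | C[C@H]1C(=O)C(C)(C)C[C@H](O[Si](C)(C)C(C)(C)C)C1 | intermediate
3 | (4R)-4-{[tert-butyl(dimethyl)silyl]oxy}-2,6,6-trimethylcyclohex-1-en-1-yl trifluoromethanesulfonate | CC1=C(OS(=O)(=O)C(F)(F)F)C(C)(C)C[C@H](O[Si](C)(C)C(C)(C)C)C1 | intermediate
4 | (2E)-3-methylpent-2-en-4-yn-1-ol | C#C/C(C)=C/CO | starting material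
5 | (2E)-5-[(4R)-4-{[tert-butyl(dimethyl)silyl]oxy}-2,6,6-trimethylcyclohex-1-en-1-yl]-3-methylpent-2-en-4-yn-1-ol | CC1=C(C#C/C(C)=C/CO)C(C)(C)C[C@H](O[Si](C)(C)C(C)(C)C)C1 | intermediate
6 | (2E)-5-[(4R)-4-{[tert-butyl(dimethyl)silyl]oxy}-2,6,6-trimethylcyclohex-1-en-1-yl]-3-methylpent-2-en-4-ynal | CC1=C(C#C/C(C)=C/C=O)C(C)(C)C[C@H](O[Si](C)(C)C(C)(C)C)C1 | intermediate
7 | (2E,4E)-7-[(4R)-4-{[tert-butyl(dimethyl)silyl]oxy}-2,6,6-trimethylcyclohex-1-en-1-yl]-5-methylhepta-2,4-dien-6-ynal | CC1=C(C#C/C(C)=C/C=C/C=O)C(C)(C)C[C@H](O[Si](C)(C)C(C)(C)C)C1 | intermediate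
8 | trimethyl{[(2E)-3-methyl-5-(trimethylsilyl)pent-2-en-4-yn-1-yl]oxy}silane | C[Si](C)(C)C#C/C(C)=C/CO[Si](C)(C)C | intermediate (not isolated)
9 | (2E)-3-methyl-5-(trimethylsilyl)pent-2-en-4-yn-1-ol | C[Si](C)(C)C#C/C(C)=C/CO | intermediate
10 | [(3E)-5-bromo-3-methylpent-3-en-1-yn-1-yl](trimethyl)silane | C[Si](C)(C)C#C/C(C)=C/CBr | intermediate
11 | diethyl [(2E)-3-methyl-5-(trimethylsilyl)pent-2-en-4-yn-1-yl]phosphonate | CCOP(=O)(C/C=C(C)/C#C[Si](C)(C)C)OCC | intermediate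
12 | tert-butyl{[(1R)-4-[(3E,5E,7E,9E)-3,10-dimethyl-12-(trimethylsilyl)dodeca-3,5,7,9-tetraene-1,11-diyn-1-yl]-3,5,5-trimethylcyclohex-3-en-1-yl]oxy}dimethylsilane | CC1=C(C#C/C(C)=C/C=C/C=C/C=C(C)/C#C[Si](C)(C)C)C(C)(C)C[C@H](O[Si](C)(C)C(C)(C)C)C1 | intermediate
13 | (1R)-4-[(3E,5E,7E,9E)-3,10-dimethyldodeca-3,5,7,9-tetraene-1,11-diyn-1-yl]-3,5,5-trimethylcyclohex-3-en-1-ol | CC1=C(C#C/C(C)=C/C=C/C=C/C=C(C)/C#C)C(C)(C)C[C@H](O)C1 | intermediate
14 | prop-2-ynoic acid | C#CC(=O)O | starting material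
15 | (2E)-2,3-dibromoprop-2-enoic acid | OC(=O)/C(Br)=C\Br | intermediate
16 | (2E,6E,8E,10E,12E)-2-bromo-15-[(4R)-4-hydroxy-2,6,6-trimethylcyclohex-1-en-1-yl]-6,13-dimethylpentadeca-2,6,8,10,12-pentaene-4,14-diynoic acid | CC1=C(C#C/C(C)=C/C=C/C=C/C=C(C)/C#C/C=C(/Br)C(=O)O)C(C)(C)C[C@H](O)C1 | intermediate (not isolated)
17 | (5Z)-3-bromo-5-[(2E,4E,6E,8E)-11-[(4R)-4-hydroxy-2,6,6-trimethylcyclohex-1-en-1-yl]-2,9-dimethylundeca-2,4,6,8-tetraen-10-yn-1-ylidene]furan-2(5H)-one | CC1=C(C#C/C(C)=C/C=C/C=C/C=C(C)/C=C2C=C(Br)C(=O)O/2)C(C)(C)C[C@H](O)C1 | intermediate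
18 | methyl (4R)-4-{[tert-butyl(dimethyl)silyl]oxy}-2,6,6-trimethylcyclohex-1-ene-1-carboxylate | CC1=C(C(=O)OC)C(C)(C)C[C@H](O[Si](C)(C)C(C)(C)C)C1 | intermediate
19 | [(4R)-4-{[tert-butyl(dimethyl)silyl]oxy}-2,6,6-trimethylcyclohex-1-en-1-yl]methanol | CC1=C(CO)C(C)(C)C[C@H](O[Si](C)(C)C(C)(C)C)C1 | intermediate
20 | [(1R,3S,6R)-3-{[tert-butyl(dimethyl)silyl]oxy}-1,5,5-trimethyl-7-oxabicyclo[4.1.0]heptan-6-yl]methanol | OC[C@@]12O[C@]1(C)C[C@@H](O[Si](C)(C)C(C)(C)C)CC2(C)C | intermediate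
21 | (1R,3S,6S)-3-{[tert-butyl(dimethyl)silyl]oxy}-1,5,5-trimethyl-7-oxabicyclo[4.1.0]heptane-6-carbaldehyde | O=C[C@@]12O[C@]1(C)C[C@@H](O[Si](C)(C)C(C)(C)C)CC2(C)C | intermediate
22 | tert-butyl(dimethyl){[(1R,3S,6S)-1,5,5-trimethyl-6-[(E)-2-(4,4,5,5-tetramethyl-1,3,2-dioxaborolan-2-yl)ethenyl]-7-oxabicyclo[4.1.0]heptan-3-yl]oxy}silane | CC1(C)OB(/C=C/[C@@]23O[C@]2(C)C[C@@H](O[Si](C)(C)C(C)(C)C)CC3(C)C)OC1(C)C | intermediate
23 | (1R,3S,6S)-1,5,5-trimethyl-6-[(E)-2-(4,4,5,5-tetramethyl-1,3,2-dioxaborolan-2-yl)ethenyl]-7-oxabicyclo[4.1.0]heptan-3-ol | CC1(C)OB(/C=C/[C@@]23O[C@]2(C)C[C@@H](O)CC3(C)C)OC1(C)C | intermediate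
24 | (5Z)-3-{(E)-2-[(1R,3S,6S)-3-hydroxy-1,5,5-trimethyl-7-oxabicyclo[4.1.0]heptan-6-yl]ethenyl}-5-[(2E,4E,6E,8E)-11-[(4R)-4-hydroxy-2,6,6-trimethylcyclohex-1-en-1-yl]-2,9-dimethylundeca-2,4,6,8-tetraen-10-yn-1-ylidene]furan-2(5H)-one | CC1=C(C#C/C(C)=C/C=C/C=C/C=C(C)/C=C2C=C(/C=C/[C@@]34O[C@]3(C)C[C@@H](O)CC4(C)C)C(=O)O/2)C(C)(C)C[C@H](O)C1 | target

**Totals.** Total step count: 19. Longest linear sequence: 9 steps (1 → 2 → 3 → 5 → 6 → 7 → 12 → 13 → 17 → 24; the epoxide branch 1 → 2 → 3 → 18 → 19 → 20 → 21 → 22 → 23 → 24 is equally long).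

**Steps most likely to fail**

Risk at step 12: the alpha C–Br bond of the freshly formed bromobutenolide may undergo a second Sonogashira coupling, or ring closure may go 6-endo instead of 5-exo. The fallback separates coupling from lactonisation and sets out from 13 and 15. Acid 15 is esterified (MeOH, H2SO4 cat.) to methyl (2E)-2,3-dibromoprop-2-enoate F1. Sonogashira coupling of 13 with F1 (Pd(PPh3)4, CuI, Et3N, 0 °C) at the beta C–Br bond should give methyl (2E,6E,8E,10E,12E)-2-bromo-15-[(4R)-4-hydroxy-2,6,6-trimethylcyclohex-1-en-1-yl]-6,13-dimethylpentadeca-2,6,8,10,12-pentaene-4,14-diynoate F2. Saponification (LiOH, THF/H2O, 0 °C) gives acid 16, now isolated, and silver-catalysed 5-exo-dig lactonisation (AgNO3 cat., acetone, dark) comes back to the route at 17.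

Risk at step 19: the aqueous base may open the enol lactone, or slow transmetalation may leave time for polyene isomerisation and palladium-induced opening of the vinyl oxirane. The fallback is a base-free Stille coupling that sets out from 21. (Dibromomethyl)tributylstannane F3 is made from CH2Br2, LiN(iPr)2 and Bu3SnCl (THF, −95 °C). Takai-type olefination of 21 with F3 (CrCl2, LiI, THF/DMF) should give tributyl{(E)-2-[(1R,3S,6S)-3-{[tert-butyl(dimethyl)silyl]oxy}-1,5,5-trimethyl-7-oxabicyclo[4.1.0]heptan-6-yl]ethenyl}stannane F4. Desilylation (Bu4NF, THF) gives (1R,3S,6S)-1,5,5-trimethyl-6-[(E)-2-(tributylstannyl)ethenyl]-7-oxabicyclo[4.1.0]heptan-3-ol F5. Stille coupling of F5 with 17 (Pd2(dba)3, AsPh3, NMP, 23 °C, dark) comes back to the route at 24.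

Risk at step 18: fluoride may attack boron and cause protodeboronation or loss of the pinacol ester during desilylation. The fallback postpones deprotection and sets out from 22. Suzuki–Miyaura coupling of 22 with 17 under the conditions of step 19 should give the mono-silyl ether (5Z)-3-{(E)-2-[(1R,3S,6S)-3-{[tert-butyl(dimethyl)silyl]oxy}-1,5,5-trimethyl-7-oxabicyclo[4.1.0]heptan-6-yl]ethenyl}-5-[(2E,4E,6E,8E)-11-[(4R)-4-hydroxy-2,6,6-trimethylcyclohex-1-en-1-yl]-2,9-dimethylundeca-2,4,6,8-tetraen-10-yn-1-ylidene]furan-2(5H)-one F6. Buffered desilylation (Bu4NF, AcOH, THF, 0 → 23 °C) comes back to the route at 24.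

**Further compounds**

F1 | step 12 | methyl (2E)-2,3-dibromoprop-2-enoate | COC(=O)/C(Br)=C\Br
F2 | step 12 | methyl (2E,6E,8E,10E,12E)-2-bromo-15-[(4R)-4-hydroxy-2,6,6-trimethylcyclohex-1-en-1-yl]-6,13-dimethylpentadeca-2,6,8,10,12-pentaene-4,14-diynoate | CC1=C(C#C/C(C)=C/C=C/C=C/C=C(C)/C#C/C=C(/Br)C(=O)OC)C(C)(C)C[C@H](O)C1
F3 | step 19 | (dibromomethyl)tributylstannane | CCCC[Sn](CCCC)(CCCC)C(Br)Br
F4 | step 19 | tributyl{(E)-2-[(1R,3S,6S)-3-{[tert-butyl(dimethyl)silyl]oxy}-1,5,5-trimethyl-7-oxabicyclo[4.1.0]heptan-6-yl]ethenyl}stannane | CCCC[Sn](CCCC)(CCCC)/C=C/[C@@]12O[C@]1(C)C[C@@H](O[Si](C)(C)C(C)(C)C)CC2(C)C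
F5 | step 19 | (1R,3S,6S)-1,5,5-trimethyl-6-[(E)-2-(tributylstannyl)ethenyl]-7-oxabicyclo[4.1.0]heptan-3-ol | CCCC[Sn](CCCC)(CCCC)/C=C/[C@@]12O[C@]1(C)C[C@@H](O)CC2(C)C
F6 | step 18 | (5Z)-3-{(E)-2-[(1R,3S,6S)-3-{[tert-butyl(dimethyl)silyl]oxy}-1,5,5-trimethyl-7-oxabicyclo[4.1.0]heptan-6-yl]ethenyl}-5-[(2E,4E,6E,8E)-11-[(4R)-4-hydroxy-2,6,6-trimethylcyclohex-1-en-1-yl]-2,9-dimethylundeca-2,4,6,8-tetraen-10-yn-1-ylidene]furan-2(5H)-one | CC1=C(C#C/C(C)=C/C=C/C=C/C=C(C)/C=C2C=C(/C=C/[C@@]34O[C@]3(C)C[C@@H](O[Si](C)(C)C(C)(C)C)CC4(C)C)C(=O)O/2)C(C)(C)C[C@H](O)C1
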